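**Remark on the chemistry (assumption):** ring A is the chlorinated acyl ring and its atoms carry primes (C1' bears the acyl carbon, C2' OH, C3' Cl, C4' OCH3, C5' H, C6' CH3); ring B is the orsellinate ring. Diene 4 is used as its mixture of double-bond isomers, and LiN(iPr)2 is taken as a commercial solution.

## Analysis of the target

Target 15 is a para-depside: two benzene rings joined only by an aryl ester between the carboxyl carbon on C1' of ring A and the oxygen on C4 of ring B. Ring B is methyl orsellinate 13 unchanged apart from acylation at O4. Ring A is pentasubstituted, with CH3 (C6'), acyl (C1'), OH (C2'), Cl (C3') and OCH3 (C4') contiguous and only C5' bearing hydrogen. There are no stereocentres, so every selectivity question is one of regio- or chemoselectivity. The sensitive groups are the depside ester (cleaved or transacylated by hydroxide, alkoxides and amines), the aryl chloride (reducing conditions), the two chelated phenols, and the electron-rich salicylic acid met on the way, which decarboxylates when warmed in acid. The difficulty is to place chlorine at C3' between two oxygens while C5' stays free, and to have O2' free but O4' methylated; electrophilic chlorination of a preformed ring does not reliably tell C3' from C5'. The strategy rests on reading ring A as two acyclic pieces: the ester carbon with C1', C2' and C3' has the pattern of a 4-chloroacetoacetate (C1' the α-carbon, C2' the ketone carbon, C3' the chloromethyl carbon), and C4'–C5'–C6' with its methyl is an acetoacetyl unit whose C4' is at the ortho-ester oxidation level. Joined head to tail, these give the arene with every substituent already in place.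

## Retrosynthetic reasoning

**Depside ester.** The acyl C–O bond between the ring A carbonyl and O4 of ring B is cut first, giving acid 12 and methyl orsellinate 13. It is the only bond between the two halves that is not part of an arene, and 13 is a commercial compound. The forward reaction has to acylate O4 of 13 in preference to O2, which is hydrogen-bonded to the neighbouring ester and more hindered. It must do so without protecting O2' of 12, which is flanked by chlorine and the carboxyl group; activation as the mixed anhydride 14 is planned.

**Carboxyl group.** Acid 12 is traced to methyl ester 10 by ester hydrolysis through the salt 11. The methyl ester is what the ring synthesis delivers, so this is a change of functional group only. The forward step has to overcome two ortho substituents without decarboxylating the product.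

**Ring A.** In 10 the bonds C3'–C4' and C1'–C6' are cut, giving diene 4 and enone 7. Any disconnection that keeps the arene intact leads back to a chlorination with a C3'/C5' ambiguity. Here chlorine, the free hydroxyl, the methyl ether, the methyl group and the ester are each fixed by the connectivity of an acyclic partner. The forward reaction must join the chlorine-bearing terminus of 4 to the dialkoxy carbon of 7 under a Lewis acid, with loss of one methoxy group (adduct 8). It must then close the ring by aldol addition of the central diene carbon to the ketone (aldol 9) and aromatise by dehydration.

**Diene.** Diene 4 is the bis(silyl enol ether) of β-keto ester 1. It is reached by two successive O-silylations: first the enol of the ketone (compound 2), then the extended enolate 3 formed by deprotonation at the chloromethyl carbon. No carbon–carbon bond is made, and 1 is commercial.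

**Enone.** Enone 7 is cut at the bond between its carbonyl carbon and the vinylic carbon, giving ketene acetal 5 and acid chloride 6. The forward step is C-acylation of the electron-rich alkene.

## Alternatives that were turned down

**Alternative 1:** The depside ester is kept and ring B is dismantled instead. Its C1–C6 and C2–C3 bonds are cut, so that C3–C6 come from a 2-pyrone and C1–C2 from an alkyne. In the forward direction the pyranyl ester A2 (6-methyl-2-oxo-2H-pyran-4-yl 3-chloro-2,4-dimethoxy-6-methylbenzoate) would be heated with the borylated propiolate A3 (methyl 3-(4,4,5,5-tetramethyl-1,3,2-dioxaborolan-2-yl)prop-2-ynoate). A [4+2] cycloaddition across C3 and C6 of the pyrone and decarboxylative cycloreversion would give arylboronate A1. Its C–B bond must then be oxidised to the C2 hydroxyl and its 2'-O-methyl group removed.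
- For: the pyrone has a single hydroxyl, so the ester bond is made with no question of which oxygen of ring B reacts. On this point it is stronger than the chosen route, which relies on the innate preference of 13 for acylation at O4. The polarisation of both partners also points to the right orientation (nucleophilic C3 of the pyrone to the boron-bearing alkyne carbon).
- Against: ring B is exactly the commercial compound 13, so building it gains nothing. The cycloaddition pairs a weakly nucleophilic 4-acyloxypyrone with an alkyne carrying two acceptor groups and would need prolonged heating, under which the enol-ester link of A2 is at risk of acyl transfer. Oxidation of the boronate and the later demethylation both have to spare two esters. The ring A acyl unit must still be made separately, and in 2'-O-methylated form.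
- Comparison: at least three operations follow the ring A acid where the chosen route needs one, and the chlorinated ring, the hard part of the molecule, is not addressed. The chosen route spends its one risky step on ring A.

**Alternative 2:** Ring A stays aromatic throughout and only its C6'–CH3 and C1'–carboxyl bonds are cut, both leading back to an aryne. In the forward direction the symmetric bromide A5 (5-bromo-2-chloro-1,3-dimethoxybenzene) would be deprotonated next to bromine by a hindered lithium amide and would eliminate to aryne A6 (4-chloro-3,5-dimethoxybenzyne). A methyl organolithium would add at the aryne carbon remote from the methoxy group, and carboxylation of the resulting aryllithium would give acid A4 (3-chloro-2,4-dimethoxy-6-methylbenzoic acid) in one flask, with no ring closed.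
- For: the symmetry of A5 makes the two deprotonation sites equivalent. The inductive effect of the neighbouring methoxy group directs the carbanion to the distal aryne carbon, so that the aryllithium sits between methyl and methoxy. Two C–C bonds arise in one operation. Counted from A5, the path to 15 (key step, esterification with 13, selective demethylation at O2') is shorter than the six steps chosen here, which is a real advantage.
- Against: A5 carries chlorine between the two methoxy groups, a position that electrophilic halogenation of a 5-substituted resorcinol diether does not favour, so its preparation adds steps that offset the saving. The methyl organolithium can undergo bromine–lithium exchange with A5 before the amide deprotonates it, the amide can add to A6 in competition, and self-trapping of the aryne lowers the efficiency of three-component couplings. A4 has both oxygens methylated, so a chelation-controlled demethylation at O2' must be carried out in the presence of the depside ester.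
- Comparison: the chosen route is longer from its commodity starting materials. In return it delivers O2' free and O4' methylated directly from the oxidation levels of the acyclic partners, and every position of ring A is fixed by connectivity and not by competing rates at a reactive intermediate.

**Alternative 3:** Ring A is again built from acyclic pieces, but on the preformed depside ester. C1'–C2' and C5'–C6' are cut, giving an oxygenated four-carbon diene and an aryl butynoate. In the forward direction the chlorinated vinylketene acetal A8 (2-chloro-1,3-dimethoxy-1-(trimethylsilyloxy)buta-1,3-diene) would add thermally across the triple bond of the ring B ester A9 (methyl 4-(but-2-ynoyloxy)-2-[(tert-butyldimethylsilyl)oxy]-6-methylbenzoate). The cyclohexadiene would aromatise on acidic work-up by loss of a methoxy group and of the trimethylsilyl group to give silyl ether A7, and removal of the remaining silyl ether would give 15.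
- For: it is the most convergent plan. There is no saponification of a hindered benzoate and no late esterification with a free salicylic acid, and on both points it is stronger than the chosen route. The regiochemistry follows from the polarised partners (the CH2 terminus of A8 to the methyl-bearing β-carbon of the ynoate).
- Against: a β-methyl ynoate is a sluggish dienophile. In A8 the chlorine on the internal carbon lowers the nucleophilicity of the diene and the fully substituted ketene-acetal terminus disfavours the reactive conformer, so heating is needed while A8 is prone to silyl transfer and hydrolysis. The aryl ester of A9 is an activated acyl donor towards the ketene acetal. The aromatisation can expel either the methoxy or the silyloxy group at C2', so the phenol and its methyl ether can both form. Ring B needs a silyl group put on and taken off.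
- Comparison: the step count ends up similar, but the risk sits in a concerted cycloaddition between two deactivated partners. The chosen route builds the same ring by stepwise polar bond formation between a strongly nucleophilic bis(silyl enol ether) and a Lewis-acid-activated acceptor, and it gives the free C2' hydroxyl unambiguously.

Key step: step 4

## Route

Step 1
Reactants: 1 methyl 4-chloroacetoacetate
Product: 2 methyl 4-chloro-3-(trimethylsilyloxy)but-2-enoate (mixture of E and Z isomers)
Conditions: Me3SiCl (1.5 equiv), Et3N (1.5 equiv), pentane, 20 °C, 48 h; filtration under argon, concentration
Reagents that add atoms: chlorotrimethylsilane, C[Si](C)(C)Cl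
Why: O-silylation of the enol of a β-keto ester under amine base (silyl enol ether formation); the conjugated enol ether should form because the C2 protons are the most acidic, and the mild base leaves the chloromethyl group untouched.

Step 2
Reactants: 2 methyl 4-chloro-3-(trimethylsilyloxy)but-2-enoate
Product: 4 4-chloro-1-methoxy-1,3-bis(trimethylsilyloxy)buta-1,3-diene, via lithium dienolate 3 (not isolated)
Conditions: LiN(iPr)2 (1.3 equiv), THF, −78 °C, 1 h; Me3SiCl (1.5 equiv), −78 → 20 °C; pentane, filtration, concentration; used crude
Reagents that add atoms: chlorotrimethylsilane, C[Si](C)(C)Cl
Why: Kinetic γ-deprotonation of the vinylogous ester at the chloromethyl carbon (the only acidic position left, further acidified by chlorine) should give the extended enolate 3, whose ester oxygen is silylated; this is the standard preparation of 1,3-bis(silyloxy)buta-1,3-dienes.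

Step 3
Reactants: 5 1,1-dimethoxyethene; 6 acetyl chloride
Product: 7 4,4-dimethoxybut-3-en-2-one
Conditions: 5 (2.1 equiv), Et2O, 0 → 20 °C; distillation under reduced pressure
Reagents that add atoms: none
Why: C-acylation of a ketene acetal: the nucleophilic CH2 carbon of 5 attacks the acid chloride and the dialkoxycarbenium ion loses a proton to give the push–pull alkene; the second equivalent of 5 takes up the HCl and collapses to methyl acetate and chloromethane, so no amine base (which could turn 6 into ketene) is needed.

Step 4
Reactants: 4 4-chloro-1-methoxy-1,3-bis(trimethylsilyloxy)buta-1,3-diene (1.3 equiv); 7 4,4-dimethoxybut-3-en-2-one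
Product: 10 methyl 3-chloro-2-hydroxy-4-methoxy-6-methylbenzoate, via open-chain adduct 8 (not isolated), via cyclic aldol 9 (not isolated)
Conditions: TiCl4 (1.1 equiv), CH2Cl2, −78 → 20 °C, 16 h; 10% aq HCl
Reagents that add atoms: none
Why: TiCl4 binds the carbonyl oxygen of 7 and makes its dialkoxy-substituted β-carbon the most electrophilic site; the chlorine-bearing terminal carbon of 4, the most nucleophilic position of the bis(silyl enol ether), should add there in Mukaiyama–Michael fashion (new C3'–C4' bond), and the adduct expels one methoxy group to restore a β-methoxy enone, giving 8 as its trichlorotitanium chelate. The central carbon of the remaining β-keto ester enolate then adds to the methyl ketone in an intramolecular aldol reaction (new C1'–C6' bond), a 6-(enolendo)-exo-trig closure in which the enolate double bond C1'=C2' lies inside the new ring and the ketone C=O outside it, giving 9. Loss of water across C1'–C6' and enolisation of the C2' ketone aromatise ring A. The closest known reaction type is the TiCl4-mediated formal [3+3] cyclocondensation of 1,3-bis(silyloxy)buta-1,3-dienes, 4-chloro dienes included, with 3-alkoxy- and 3-silyloxy-enones to give salicylates. No stereocentre is formed in the product, so the double-bond geometry of 4 and the transient centres of 8 and 9 do not matter. The step needs regioselectivity (terminal carbon to the ketene-acetal carbon, central carbon to the ketone); it is secured because the conjugate position of the activated enone is more electrophilic than the ketone carbonyl, after which only the six-ring aldol closure is open to the second nucleophilic carbon. It also needs C- over O-attack and retention of chlorine, which the low temperature of the first addition and the absence of base should ensure.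

Step 5
Reactants: 10 methyl 3-chloro-2-hydroxy-4-methoxy-6-methylbenzoate
Product: 12 3-chloro-2-hydroxy-4-methoxy-6-methylbenzoic acid, via dipotassium salt 11 (not isolated)
Conditions: KOH (6 equiv), DMSO/H2O 4:1, 80 °C; then 2 M aq HCl, 0 °C
Reagents that add atoms: potassium hydroxide, [K+].[OH-]
Why: Saponification by acyl–oxygen cleavage; poorly solvated hydroxide in aqueous DMSO should overcome the two ortho substituents and the deactivating phenoxide, and cold acidification of 11 limits decarboxylation of the electron-rich salicylic acid.

Step 6
Reactants: 12 3-chloro-2-hydroxy-4-methoxy-6-methylbenzoic acid; 13 methyl 2,4-dihydroxy-6-methylbenzoate (methyl orsellinate)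
Product: 15 methyl 4-[(3-chloro-2-hydroxy-4-methoxy-6-methylbenzoyl)oxy]-2-hydroxy-6-methylbenzoate, via mixed anhydride 14 (not isolated)
Conditions: (CF3CO)2O (4 equiv), toluene, 0 → 20 °C, 4 h; aq NaHCO3
Reagents that add atoms: none
Why: Trifluoroacetic anhydride-mediated depside esterification: the acid is activated as mixed anhydride 14 and acylates the 4-hydroxyl of 13, which is more nucleophilic than the chelated, flanked 2-hydroxyl; the 2'-hydroxyl of 12 is hindered between chlorine and the acyl group and hydrogen-bonded, so self-acylation should be slow, and any aryl trifluoroacetates hydrolyse on work-up.

## Compound list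

1 | methyl 4-chloroacetoacetate (methyl 4-chloro-3-oxobutanoate) | COC(=O)CC(=O)CCl | starting material
2 | methyl 4-chloro-3-(trimethylsilyloxy)but-2-enoate (mixture of E and Z isomers) | COC(=O)C=C(CCl)O[Si](C)(C)C | intermediate
3 | lithium 4-chloro-1-methoxy-3-(trimethylsilyloxy)buta-1,3-dien-1-olate (not isolated) | [Li+].[O-]C(OC)=CC(O[Si](C)(C)C)=CCl | intermediate
4 | 4-chloro-1-methoxy-1,3-bis(trimethylsilyloxy)buta-1,3-diene (mixture of geometric isomers) | COC(O[Si](C)(C)C)=CC(O[Si](C)(C)C)=CCl | intermediate
5 | 1,1-dimethoxyethene | C=C(OC)OC | starting material
6 | acetyl chloride | CC(Cl)=O | starting material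
7 | 4,4-dimethoxybut-3-en-2-one | CC(=O)C=C(OC)OC | intermediate
8 | methyl 4-chloro-5-methoxy-3,7-dioxooct-5-enoate (open-chain adduct, held as its trichlorotitanium chelate, not isolated; configuration at C4 and at the double bond undefined) | COC(=O)CC(=O)C(Cl)C(OC)=CC(C)=O | intermediate
9 | methyl 3-chloro-6-hydroxy-4-methoxy-6-methyl-2-oxocyclohex-4-ene-1-carboxylate (cyclic aldol, mixture of diastereomers, not isolated) | COC(=O)C1C(=O)C(Cl)C(OC)=CC1(C)O | intermediate
10 | methyl 3-chloro-2-hydroxy-4-methoxy-6-methylbenzoate | COC(=O)c1c(C)cc(OC)c(Cl)c1O | intermediate
11 | dipotassium 3-chloro-4-methoxy-6-methyl-2-oxidobenzoate (not isolated) | COc1cc(C)c(C(=O)[O-])c([O-])c1Cl.[K+].[K+] | intermediate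
12 | 3-chloro-2-hydroxy-4-methoxy-6-methylbenzoic acid | COc1cc(C)c(C(=O)O)c(O)c1Cl | intermediate
13 | methyl 2,4-dihydroxy-6-methylbenzoate (methyl orsellinate) | COC(=O)c1c(C)cc(O)cc1O | starting material
14 | 3-chloro-2-hydroxy-4-methoxy-6-methylbenzoic trifluoroacetic anhydride (not isolated) | COc1cc(C)c(C(=O)OC(=O)C(F)(F)F)c(O)c1Cl | intermediate
15 | methyl 4-[(3-chloro-2-hydroxy-4-methoxy-6-methylbenzoyl)oxy]-2-hydroxy-6-methylbenzoate | COC(=O)c1c(C)cc(OC(=O)c2c(C)cc(OC)c(Cl)c2O)cc1O | target

## Step count and risk

Total step count: 6. Longest linear sequence: 5 steps (steps 1, 2, 4, 5, 6); step 3 is a one-step branch that joins at step 4.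

**Step 4 (key step).** The first C–C bond formation may be slow, because chlorine lowers the nucleophilicity of the diene terminus and adds bulk there. Lewis-acid desilylation of 4 and self-condensation of 7 could then win, and partial 1,2-attack at the ketone would erode the regiochemistry. The fallback gives up the ring construction and sets out from the commercial compound 13. Chlorination with SO2Cl2 (1 equiv, Et2O, 0 °C) would give methyl 3-chloro-2,4-dihydroxy-6-methylbenzoate F1. Selective methylation of its non-chelated 4-hydroxyl with CH3I and K2CO3 in acetone would lead back to the route at 10. Competing chlorination at C5 and double chlorination are expected, so F1 would have to be separated by chromatography.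

**Step 2.** The lithium dienolate 3 has α-chloro carbanion character and may decompose by self-alkylation or be lost through C-silylation, and 4 may hydrolyse on handling. The fallback moves the chlorine to the end of the ring A synthesis and sets out from 7. Methyl acetoacetate F2 would be silylated as in steps 1 and 2, through methyl 3-(trimethylsilyloxy)but-2-enoate F3, to 1-methoxy-1,3-bis(trimethylsilyloxy)buta-1,3-diene F4. F4 would be cyclised with 7 under TiCl4 to methyl 2-hydroxy-4-methoxy-6-methylbenzoate F5. Chlorination of F5 with SO2Cl2 in CH2Cl2 at 0 °C would rejoin the route at 10. Here too chlorination at C5 competes with that at C3, so a separation of regioisomers is foreseen.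

**Step 5.** Hydroxide attack at the doubly ortho-substituted, phenoxide-deactivated ester may stall, and forcing it or acidifying warm may cause decarboxylation. The fallback breaks the other bond of the ester. Starting from 10, lithium propane-1-thiolate (LiSC3H7, 3 equiv) in N,N'-dimethylpropyleneurea at 20 °C would attack the ester methyl group by SN2 and release the carboxylate; cold acidification would return to the route at 12. The aryl methyl ether should survive at this temperature. No new compound arises on this path (F0).

**Step 6.** The acylium-like mixed anhydride 14 may acylate the free 2'-hydroxyl of another molecule of 12 to give oligoesters, may attack the electron-rich ring carbons or O2 of 13, or may react incompletely because the acyl carbon is flanked on both sides. The fallback masks the 2'-hydroxyl and sets out from 10. Benzylation (benzyl bromide, K2CO3, DMF) would give methyl 2-(benzyloxy)-3-chloro-4-methoxy-6-methylbenzoate F6. Saponification (KOH, DMSO/H2O) would give 2-(benzyloxy)-3-chloro-4-methoxy-6-methylbenzoic acid F7. Coupling of F7 with 13 by N,N'-dicyclohexylcarbodiimide and catalytic 4-(dimethylamino)pyridine in CH2Cl2 would give methyl 4-{[2-(benzyloxy)-3-chloro-4-methoxy-6-methylbenzoyl]oxy}-2-hydroxy-6-methylbenzoate F8. BCl3 in CH2Cl2 at −78 °C, which cleaves the benzyl ether chelated to the ortho carbonyl without reducing the aryl chloride, would arrive at the target 15.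

## Further compounds

F1 | step 4 | methyl 3-chloro-2,4-dihydroxy-6-methylbenzoate | COC(=O)c1c(C)cc(O)c(Cl)c1O
F2 | step 2 | methyl acetoacetate | COC(=O)CC(C)=O
F3 | step 2 | methyl 3-(trimethylsilyloxy)but-2-enoate | COC(=O)C=C(C)O[Si](C)(C)C
F4 | step 2 | 1-methoxy-1,3-bis(trimethylsilyloxy)buta-1,3-diene | COC(O[Si](C)(C)C)=CC(=C)O[Si](C)(C)C
F5 | step 2 | methyl 2-hydroxy-4-methoxy-6-methylbenzoate | COC(=O)c1c(C)cc(OC)cc1O
F0 | step 5 | none | none
F6 | step 6 | methyl 2-(benzyloxy)-3-chloro-4-methoxy-6-methylbenzoate | COC(=O)c1c(C)cc(OC)c(Cl)c1OCc2ccccc2
F7 | step 6 | 2-(benzyloxy)-3-chloro-4-methoxy-6-methylbenzoic acid | COc1cc(C)c(C(=O)O)c(OCc2ccccc2)c1Cl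
F8 | step 6 | methyl 4-{[2-(benzyloxy)-3-chloro-4-methoxy-6-methylbenzoyl]oxy}-2-hydroxy-6-methylbenzoate | COC(=O)c1c(C)cc(OC(=O)c2c(C)cc(OC)c(Cl)c2OCc3ccccc3)cc1O
A1 | alternative 1 | methyl 4-[(3-chloro-2,4-dimethoxy-6-methylbenzoyl)oxy]-6-methyl-2-(4,4,5,5-tetramethyl-1,3,2-dioxaborolan-2-yl)benzoate | COC(=O)c1c(C)cc(OC(=O)c2c(C)cc(OC)c(Cl)c2OC)cc1B1OC(C)(C)C(C)(C)O1
A2 | alternative 1 | 6-methyl-2-oxo-2H-pyran-4-yl 3-chloro-2,4-dimethoxy-6-methylbenzoate | COc1cc(C)c(C(=O)OC2=CC(=O)OC(C)=C2)c(OC)c1Cl
A3 | alternative 1 | methyl 3-(4,4,5,5-tetramethyl-1,3,2-dioxaborolan-2-yl)prop-2-ynoate | COC(=O)C#CB1OC(C)(C)C(C)(C)O1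
A4 | alternative 2 | 3-chloro-2,4-dimethoxy-6-methylbenzoic acid | COc1cc(C)c(C(=O)O)c(OC)c1Cl
A5 | alternative 2 | 5-bromo-2-chloro-1,3-dimethoxybenzene | COc1cc(Br)cc(OC)c1Cl
A6 | alternative 2 | 4-chloro-3,5-dimethoxybenzyne | COC1=C(Cl)C(OC)=CC#C1
A7 | alternative 3 | methyl 2-[(tert-butyldimethylsilyl)oxy]-4-[(3-chloro-2-hydroxy-4-methoxy-6-methylbenzoyl)oxy]-6-methylbenzoate | COC(=O)c1c(C)cc(OC(=O)c2c(C)cc(OC)c(Cl)c2O)cc1O[Si](C)(C)C(C)(C)C
A8 | alternative 3 | 2-chloro-1,3-dimethoxy-1-(trimethylsilyloxy)buta-1,3-diene | C=C(OC)C(Cl)=C(OC)O[Si](C)(C)C
A9 | alternative 3 | methyl 4-(but-2-ynoyloxy)-2-[(tert-butyldimethylsilyl)oxy]-6-methylbenzoate | CC#CC(=O)Oc1cc(C)c(C(=O)OC)c(O[Si](C)(C)C(C)(C)C)c1
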